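The ring you are after is the number you will read in each flask, and the thing to watch is whether the reading falls while ring is still being made or long after that.

| flask | starting material | temperature | remark | time |
|---|---|---|---|---|
| Thursday's | 0.055 M | 35 °C | run made earlier |  |
| Monday's | 0.083 M | 70 °C | run made earlier |  |
| dawn | 0.11 M | 40 °C |  | 4.0 min |
| summer | 0.11 M | 100 °C |  | 4.0 min |
| winter | 0.11 M | 70 °C |  | 4.0 min |

Thursday's run (percent of the starting material charged)

| time / min | ring / % |
|---|---|
| 0.250 | 0 |
| 0.833 | 0 |
| 1.33 | 1.5 |
| 2.50 | 1.9 |
| 3.00 | 2.7 |

Monday's run (percent of the starting material charged)

| time / s | ring / % |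
|---|---|
| 10.0 | 7.4 |
| 12.0 | 7.9 |
| 20.0 | 13.7 |
| 40.0 | 22.0 |

(each reading ± 0.5 percentage points)

- the earlier runs were read with a standard deviation of 0.5 percentage points

* the best flask by amount of ring, in percent of the starting material charged; "all alike" if 1.5 percentage points covers them all (dawn / summer / winter / all alike)
* amount of ring at the end, in percent of the starting material charged, dawn
* amount of ring at the end, in percent of the starting material charged, summer
* amount of ring at the end, in percent of the starting material charged, winter

Monday's first reading, 7.4% after 10.0 s, means that the early pace would turn the whole charge into ring in 2.25 min; this is the fill time. Thursday's last reading gives 111 min, though a reading that small carries its scatter of 0.5 points. The charges differ too, so treat what follows as a rough ladder. Spacing the logarithm of the fill time evenly with temperature gives 0.0797 min for summer and 63.7 min for dawn.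

Now hold each rung against the 4.0 min of the reading. Summer fits 50.2 fill times into it, so on this estimate its filling ends early, and whatever happens to ring afterwards has the rest of the run. Winter, at Monday's temperature but with a larger charge, fits 1.78 of Monday's fill times: on this estimate it is read about when filling ends. Dawn gets 6.28% of a fill time, so it is still filling, and that fraction is my figure for its ring. I would bet on winter.

The forecast says winter is best, with 8% for dawn, above my figure, 45% for summer and 58% for winter. Of summer it says: “This is very uncertain, anywhere from 10 to 95%.”

The flasks give 4.54% at dawn, 25.1% in summer and 41.2% in winter, so winter is best.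

    starting material → ring (k = 0.140 s⁻¹, Ea = 101 kJ mol⁻¹)
    2 starting material → open dimer (k = 0.430 M⁻¹ s⁻¹, Ea = 52.0 kJ mol⁻¹)
    starting material + open dimer → open trimer (k = 0.180 M⁻¹ s⁻¹, Ea = 78.0 kJ mol⁻¹)
    ring ⇌ isomer of the product (K = 9.60, k = 0.00520 s⁻¹, Ea = 98.0 kJ mol⁻¹, ΔH = −56.0 kJ mol⁻¹)
    (constants at 100 °C)

So in summer you are watching the ring, the kinetic product, leave. With an estimated fill time of 0.0797 min against Monday's 2.25 min, summer has 97% of its ring-making up to the reading behind it after 0.400 min. The same flask stopped at 1.0 min, which is 12.5 fill times, holds 0.012% starting material and 57.5% ring. Ring is by then draining into the isomer of the product, which holds 18.2% at that moment and 50.7% at the reading in summer; this step is the main reason for the low reading: with it struck out, summer ends at 75.7% ring instead of 25.1%.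

Readings and results are simulated for substances that don't exist; scatter was added.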